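(The earlier runs and the new flask are calculated with made-up constants; the scatter is artificial.)

Amounts first: in the epsilon run, 1.25 mM of starting material is missing from the balance at 6.00 min, close to the 1.3 mM of catalyst charged, so I take the catalyst to carry that much as a load.

| flask | starting material | reagent | free catalyst | remark | time |
|---|---|---|---|---|---|
| epsilon | 4.7 mM | 13 mM | 1.3 mM | run made earlier |  |
| beta | 20 mM | 13 mM | 1.3 mM | run made earlier |  |
| south-west | 6.0 mM | 13.0 mM | 1.3 mM |  | 2.5 h |
| south-east | 12 mM | 13.0 mM | 1.3 mM |  | 2.5 h |
| north-east | 25 mM | 13.0 mM | 1.3 mM |  | 2.5 h |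

| run | time / min | target / % | starting material / % |
|---|---|---|---|
| epsilon | 6.00 | 25.7 | 47.7 |
| epsilon | 10.0 | 44.6 | 29.2 |
| epsilon | 15.0 | 68.0 | 8.3 |
| epsilon | 20.0 | 85.4 | 1.1 |
| epsilon | 30.0 | 97.8 | 0 |
| epsilon | 50.0 | 99.2 | 0 |
| epsilon | 80.0 | 98.5 | 0 |
| beta | 6.00 | 5.1 | 86.8 |
| beta | 10.0 | 10.5 | 81.7 |
| beta | 15.0 | 16.8 | 74.6 |
| beta | 20.0 | 19.8 | 67.0 |
| beta | 30.0 | 27.5 | 50.2 |
| beta | 50.0 | 38.6 | 29.6 |
| beta | 80.0 | 46.5 | 9.2 |

(each reading ± 1 percentage point)

- what was read earlier has a scatter of 1 percentage point, one standard deviation
- "hardly changes" means that all values lie within two and a half points (for a concentration: within two and a half percent of the largest)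

- [target] at the end for south-west, south-east, north-east, in this order
- how the row runs (hardly changes / rises, then falls / falls, then rises / falls all the way / rises all the way)

I begin with the main step alone. In the epsilon run, target grows between 6.00 min and 20.0 min at a steady reading of v = 0.200 mM min⁻¹, a zero-order rate. Over 2.5 h that amounts to 30.0 mM, more than the largest charge, so this step by itself makes target equal to the charge, and the row rises all the way.

Now I add a second process. In the beta run the balance gap keeps growing between 30.0 min and 80.0 min, and I read this as starting material and target destroying each other, one of each per event. Events run there at 0.0440 mM min⁻¹, while the root of the product of starting material A and target P averages 6.25 mM. Dividing the loss rate by v removes time: each mM of target made costs A·P divided by the square of c*, the waste scale 13.3 mM, whose square is the value of A·P at which loss equals making. Summing while P climbs to a, the charge less the load, gives an event tally E, a cubed over 6 times c* squared. Each event costs two targets, the one eaten and the one never made. South-west therefore has E = 0.0973 mM and target 5.81 mM; south-east has E = 1.15 mM and target 9.70 mM.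

Last comes the reagent. At 80.0 min the beta run has made 13.1 mM of target, events counted, which is about the reagent charge, so I assume one reagent per target. North-east charges more starting material than reagent, so the tally stops at 13.0 mM made, with 7.15 mM of events and target 5.85 mM. Afterwards starting material and target fall together, their difference staying at D = 2.30 mM. Integrating to 2.5 h gives 4.48 mM, so my row rises, then falls.

The forecast gives 5.7 mM, 9.3 mM and 7.5 mM, rises, then falls, holding that at the top charge “the catalyst fades while starting material remains and keeps eating target”, and at north-east my figure lies lower.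

The flasks give 5.81 mM, 10.2 mM and 5.36 mM: rises, then falls.

    starting material + free catalyst → catalyst intermediate A (k = 41.3 L mol⁻¹ s⁻¹)
    catalyst intermediate A ⇌ catalyst intermediate B (K = 1.46, k = 0.0594 s⁻¹)
    reagent + catalyst intermediate B → catalyst intermediate C (k = 3.46 L mol⁻¹ s⁻¹)
    catalyst intermediate C ⇌ catalyst intermediate D (K = 0.300, k = 0.0260 s⁻¹)
    catalyst intermediate D → free catalyst + target (k = 0.0195 s⁻¹)
    free catalyst → spent catalyst (k = 9.49 × 10⁻⁴ s⁻¹)
    starting material + target → side product (k = 0.0202 L mol⁻¹ s⁻¹)

At 1.25 h the north-east flask holds 1.03% of its reagent, the limiting reagent there, while 23.1% of its starting material still stands, whereas the south-east flask at 1.25 h holds 0% of starting material and 14.7% of its reagent. With the same c*, the south-east tally is 1.15 mM, and that flask's side product, 15.1% counted as two, stands for 0.905 mM of events. North-east target goes from 30.0% at 1.25 h to 21.4% at 2.50 h, and at 25.0 h reads 9.23%, which is 2.31 mM.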